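## Retrosynthetic overview

1. The dihydropyran (ring B) is formed last, closed at C4–C4a by an intramolecular aldol addition of the enol-ether carbon of a vinylogous ester onto a tethered aldehyde; this step also sets C4.
2. The aldehyde comes from oxidative cleavage of a terminal alkene; the O1–C8a bond comes from addition–elimination of a homoallylic alkoxide on 3-chlorocyclohex-2-en-1-one.
3. The carbocycle (ring A) is not constructed; it is carried in whole from cyclohexane-1,3-dione (made from resorcinol).
4. The C2 stereocentre comes from (R)-epichlorohydrin: vinyl Grignard opening and re-closure to (R)-allyloxirane, then opening with hexadecylmagnesium bromide.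
5. Three short branches (epoxide, Grignard reagent, chloroenone) meet in two unions; ring order is A (brought in) then B (aldol).

Assumption: the chain in the SMILES is read as n-heptadecyl (17 carbons) and the target as the (2S,4R) isomer, in which the chain and the hydroxyl are cis.

## Route

Step 1
Reactants: 1 (R)-epichlorohydrin; 2 vinylmagnesium bromide
Product: 4 (2R)-2-(prop-2-en-1-yl)oxirane, via (2R)-1-chloropent-4-en-2-ol 3 (not isolated)
Conditions: 2 (1.2 equiv), CuI (5 mol%), THF, −78 to −20 °C; then aq NaOH (4 M), rt; Et2O extraction, distillation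
Reagents that add atoms: none
Why: Copper-catalysed Grignard opening of the epoxide at its CH2 carbon, then intramolecular Williamson closure of the chlorohydrin, moves the oxirane without touching the C–O bond of the stereocentre, so the configuration of 1 is carried into 4.

Step 2
Reactants: 5 1-bromohexadecane
Product: 6 hexadecylmagnesium bromide (THF solution, titrated)
Conditions: Mg turnings, I2 (cat.), THF, 40–60 °C
Reagents that add atoms: magnesium, [Mg]
Why: Grignard formation by magnesium insertion into a primary alkyl bromide; no stereocentre is involved.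

Step 3
Reactants: 4 (2R)-2-(prop-2-en-1-yl)oxirane; 6 hexadecylmagnesium bromide
Product: 7 (4S)-henicos-1-en-4-ol
Conditions: 6 (1.3 equiv), CuI (10 mol%), THF, −40 to 0 °C; aq NH4Cl
Reagents that add atoms: none
Why: Copper-catalysed SN2 opening of the terminal epoxide at its CH2 carbon leaves the carbinol C–O bond untouched; the descriptor changes to S only because the new heptadecyl arm ranks below allyl.

Step 4
Reactants: 8 resorcinol
Product: 9 cyclohexane-1,3-dione
Conditions: HCO2Na (1.2 equiv), Pd/C (5%), H2O, 40–50 °C; then HCl to pH 3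
Reagents that add atoms: none
Why: Palladium-catalysed transfer hydrogenation with formate as the hydride donor stops at the stabilised enolate of the 1,3-dione, which is released on acidification.

Step 5
Reactants: 9 cyclohexane-1,3-dione
Product: 10 3-chlorocyclohex-2-en-1-one
Conditions: (COCl)2 (1.1 equiv), DMF (cat.), CH2Cl2, 0 °C to rt
Reagents that add atoms: oxalyl chloride, ClC(=O)C(=O)Cl
Why: Vilsmeier-type activation of the enol (a vinylogous acid) followed by chloride addition–elimination gives the vinylogous acid chloride.

Step 6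
Reactants: 7 (4S)-henicos-1-en-4-ol; 10 3-chlorocyclohex-2-en-1-one
Product: 12 3-{[(4S)-henicos-1-en-4-yl]oxy}cyclohex-2-en-1-one, via sodium (4S)-henicos-1-en-4-olate 11 (not isolated)
Conditions: NaH (1.1 equiv), THF, 0 °C; then 10 (1.2 equiv), 0 °C to rt
Reagents that add atoms: none
Why: Intermolecular oxa-Michael addition–elimination of the secondary alkoxide on the β-chloroenone forms the vinylogous ester with retention, because the O–C bond of the stereocentre is never broken.

Step 7
Reactants: 12 3-{[(4S)-henicos-1-en-4-yl]oxy}cyclohex-2-en-1-one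
Product: 14 (3S)-3-[(3-oxocyclohex-1-en-1-yl)oxy]icosanal, via vicinal diol 13 (not isolated)
Conditions: OsO4 (2 mol%), NaIO4 (4 equiv), 2,6-lutidine (2 equiv), dioxane/H2O (3:1), rt; used promptly
Reagents that add atoms: OsO4 (osmium tetroxide), O=[Os](=O)(=O)=O; NaIO4 (sodium metaperiodate), [Na+].[O-]I(=O)(=O)=O
Why: Lemieux–Johnson oxidation (dihydroxylation, then glycol cleavage) should cut the monosubstituted alkene in preference to the trisubstituted push–pull enone alkene, and the buffered medium spares the β-oxy aldehyde and the stereocentre.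

Step 8
Reactants: 14 (3S)-3-[(3-oxocyclohex-1-en-1-yl)oxy]icosanal
Product: 15 (2S,4R)-2-heptadecyl-4-hydroxy-2,3,4,6,7,8-hexahydro-5H-chromen-5-one
Conditions: TiCl4 (1.2 equiv), CH2Cl2, −78 °C; sat. aq NaHCO3 added at −78 °C
Reagents that add atoms: none
Why: Intramolecular aldol addition (Mukaiyama/Prins type, possibly relayed through a chloride-capped titanium enolate as in TiCl4-mediated Baylis–Hillman-type aldols) closes the six-membered ring; with Ti bridging the aldehyde and ring-carbonyl oxygens and the heptadecyl group equatorial in a chair-like transition state, the new C–O bond should be pseudo-equatorial and cis to the chain (4R).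

## Compound list

1 | (R)-epichlorohydrin, (2R)-2-(chloromethyl)oxirane | ClC[C@H]1CO1 | starting material
2 | vinylmagnesium bromide | C=C[Mg]Br | starting material
3 | (2R)-1-chloropent-4-en-2-ol | ClC[C@H](O)CC=C | intermediate
4 | (2R)-2-(prop-2-en-1-yl)oxirane | C=CC[C@@H]1CO1 | intermediate
5 | 1-bromohexadecane | CCCCCCCCCCCCCCCCBr | starting material
6 | hexadecylmagnesium bromide | CCCCCCCCCCCCCCCC[Mg]Br | intermediate
7 | (4S)-henicos-1-en-4-ol | C=CC[C@@H](O)CCCCCCCCCCCCCCCCC | intermediate
8 | resorcinol | Oc1cccc(O)c1 | starting material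
9 | cyclohexane-1,3-dione | O=C1CCCC(=O)C1 | intermediate
10 | 3-chlorocyclohex-2-en-1-one | ClC1=CC(=O)CCC1 | intermediate
11 | sodium (4S)-henicos-1-en-4-olate | C=CC[C@@H]([O-])CCCCCCCCCCCCCCCCC.[Na+] | intermediate
12 | 3-{[(4S)-henicos-1-en-4-yl]oxy}cyclohex-2-en-1-one | C=CC[C@@H](OC1=CC(=O)CCC1)CCCCCCCCCCCCCCCCC | intermediate
13 | 3-{[(4S)-1,2-dihydroxyhenicosan-4-yl]oxy}cyclohex-2-en-1-one (both C2 epimers) | OCC(O)C[C@@H](OC1=CC(=O)CCC1)CCCCCCCCCCCCCCCCC | intermediate
14 | (3S)-3-[(3-oxocyclohex-1-en-1-yl)oxy]icosanal | O=CC[C@@H](OC1=CC(=O)CCC1)CCCCCCCCCCCCCCCCC | intermediate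
15 | (2S,4R)-2-heptadecyl-4-hydroxy-2,3,4,6,7,8-hexahydro-5H-chromen-5-one | CCCCCCCCCCCCCCCCC[C@H]1C[C@@H](O)C2=C(CCCC2=O)O1 | target

## Step count and risks

Total step count: 8.
Longest linear sequence: 5 (steps 1, 3, 6, 7, 8). The other two branches (steps 2, 3, 6, 7, 8 and steps 4, 5, 6, 7, 8) are also 5 long.

The three steps most likely to fail:

Step 8 (the aldol ring closure, highest risk). A vinylogous ester is a weak π-nucleophile, and TiCl4 bound to its carbonyl weakens it further. The aldehyde can also lose the vinylogous carboxylate by β-elimination, and the cis selectivity rests on a chelation model with no close precedent. The fallback sets out from 12. Iodination at the enone α-carbon (I2, pyridine, CH2Cl2) gives 3-{[(4S)-henicos-1-en-4-yl]oxy}-2-iodocyclohex-2-en-1-one F1. The same OsO4/NaIO4 cleavage then gives (3S)-3-[(2-iodo-3-oxocyclohex-1-en-1-yl)oxy]icosanal F2. CrCl2 (4 equiv) with NiCl2 (1 mol%) in DMF at rt (intramolecular Nozaki–Hiyama–Kishi reaction) adds the alkenyl–chromium bond to the aldehyde and comes back to the route at 15. The C4 epimers would be separated by chromatography if both form.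

Step 6 (the alkoxide coupling). The secondary sodium alkoxide may deprotonate the chloroenone at its γ or α′ position instead of adding, giving self-condensation. The fallback sets out from 9 and 7. Compound 9 with MeOH and TsOH (cat.) at reflux gives 3-methoxycyclohex-2-en-1-one F3. Heating 7 with F3 and TsOH (cat.) in toluene while distilling out methanol (acid-catalysed vinylogous transesterification, retention at the carbinol carbon) comes back to the route at 12.

Step 7 (the alkene cleavage). OsO4 may also attack the enol-ether alkene of the vinylogous ester, and the aldehyde may eliminate during the reaction or on isolation. The fallback sets out from 7 and installs the oxygens before the vinylogous ester exists. OsO4 (1 mol%) with N-methylmorpholine N-oxide in acetone/H2O gives (4S)-henicosane-1,2,4-triol F4. 2,2-Dimethoxypropane with pyridinium p-toluenesulfonate gives the terminal acetonide (2S)-1-(2,2-dimethyl-1,3-dioxolan-4-yl)nonadecan-2-ol F5. NaH and then 10 in THF give 3-{[(2S)-1-(2,2-dimethyl-1,3-dioxolan-4-yl)nonadecan-2-yl]oxy}cyclohex-2-en-1-one F6. H5IO6 in EtOAc at rt removes the acetonide and cleaves the glycol in one operation, passing through 13 in the flask, and comes back to the route at 14.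

## Further compounds

F1 | step 8 | 3-{[(4S)-henicos-1-en-4-yl]oxy}-2-iodocyclohex-2-en-1-one | C=CC[C@@H](OC1=C(I)C(=O)CCC1)CCCCCCCCCCCCCCCCC
F2 | step 8 | (3S)-3-[(2-iodo-3-oxocyclohex-1-en-1-yl)oxy]icosanal | O=CC[C@@H](OC1=C(I)C(=O)CCC1)CCCCCCCCCCCCCCCCC
F3 | step 6 | 3-methoxycyclohex-2-en-1-one | COC1=CC(=O)CCC1
F4 | step 7 | (4S)-henicosane-1,2,4-triol (both C2 epimers) | OCC(O)C[C@@H](O)CCCCCCCCCCCCCCCCC
F5 | step 7 | (2S)-1-(2,2-dimethyl-1,3-dioxolan-4-yl)nonadecan-2-ol | CC1(C)OCC(C[C@@H](O)CCCCCCCCCCCCCCCCC)O1
F6 | step 7 | 3-{[(2S)-1-(2,2-dimethyl-1,3-dioxolan-4-yl)nonadecan-2-yl]oxy}cyclohex-2-en-1-one | CC1(C)OCC(C[C@@H](OC2=CC(=O)CCC2)CCCCCCCCCCCCCCCCC)O1
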